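## Retrosynthetic overview

- The target comes from its 15-deoxy lactone by a last allylic C–H hydroxylation at C15.
- The key C–O step is a palladium-catalysed cis-1,4 addition of acetic acid to a macrocyclic diene monoepoxide: the C3–OAc bond is formed, and the oxirane oxygen left on C6 closes the cis-fused γ-lactone.
- The diene monoepoxide comes from a ten-membered dienol by C8–OH-directed epoxidation of C5=C6 and methacrylation; the carbocycle is closed by ring-closing metathesis at C5=C6.
- The metathesis substrate comes from an indium Barbier coupling (C7–C8) followed by hydroxyl-directed, enantiomer-selecting epoxidation of C1=C10, so every oxygen stereocentre is relayed from C8–OH.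
- The Z-configured aldehyde comes from 3-methylanisole (Birch reduction, selective ozonolysis); the bromide comes from acrolein and methyl acrylate. Ring order: C1–C10 oxirane, ten-membered carbocycle, C5–C6 oxirane (consumed), γ-lactone.

Assumption 1: ring positions use germacrane numbering (ring C1–C10; C11 on C7 carries carbonyl C12 and methylene C13; C14 on C10; C15 on C4), and the target is taken exactly as drawn (cis-fused 12,6-lactone, cis-1,10-epoxide, 4Z).
Assumption 2: the bishydroxamic acid ligand of step 9 is chosen as the enantiomer matched to the (7R,8R)-alcohol.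

## Route

Step 1
Reactants: 1 acrolein; 2 methyl acrylate
Product: 3 methyl 3-hydroxy-2-methylidenepent-4-enoate (racemic)
Conditions: DABCO (20 mol %), excess 2, neat, rt
Reagents that add atoms: none
Why: Morita–Baylis–Hillman reaction, in which the DABCO–acrylate enolate adds 1,2 to the aldehyde of acrolein; the racemic carbinol centre is erased in step 2.

Step 2
Reactants: 3 methyl 3-hydroxy-2-methylidenepent-4-enoate
Product: 4 methyl (2Z)-2-(bromomethyl)penta-2,4-dienoate
Conditions: PBr3 (0.4 equiv), Et2O, −10 to 0 °C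
Reagents that add atoms: phosphorus tribromide, BrP(Br)Br
Why: Allylic bromination of a Baylis–Hillman alcohol with SN2′ transposition gives the conjugated primary bromide with the vinyl group cis to CH2Br.

Step 3
Reactants: 5 3-methylanisole
Product: 6 1-methoxy-5-methylcyclohexa-1,4-diene
Conditions: Li, liquid NH3, t-BuOH, THF, −78 to −33 °C
Reagents that add atoms: none
Why: Birch reduction leaves both donor substituents on separate sp2 carbons, giving the 1,4-diene with one enol ether and one methyl-bearing alkene.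

Step 4
Reactants: 6 1-methoxy-5-methylcyclohexa-1,4-diene
Product: 8 methyl (3Z)-3-methyl-6-oxohex-3-enoate, via hydroperoxy acetal 7 (not isolated)
Conditions: O3 (1.0 equiv), CH2Cl2/MeOH, −78 °C; then Me2S, −78 °C to rt
Reagents that add atoms: ozone, [O-][O+]=O
Why: Chemoselective ozonolysis of the electron-rich enol ether bond opens the ring to an ester (C8) and an aldehyde (C3), while the ring-derived trisubstituted alkene keeps its Z geometry (C9 and C2 cis).

Step 5
Reactants: 8 methyl (3Z)-3-methyl-6-oxohex-3-enoate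
Product: 9 methyl (3Z,6Z)-7-iodo-3-methylocta-3,6-dienoate
Conditions: [Ph3PCH(I)CH3]I, NaN(SiMe3)2, THF, −78 °C; then 8, −78 to −20 °C
Reagents that add atoms: (1-iodoethyl)triphenylphosphonium iodide, CC(I)[P+](c1ccccc1)(c1ccccc1)c1ccccc1.[I-]
Why: Stork–Zhao-type Wittig olefination with the α-iodo ylide is Z-selective for aldehydes (iodine cis to the chain) and installs C4 and C15.

Step 6
Reactants: 9 methyl (3Z,6Z)-7-iodo-3-methylocta-3,6-dienoate
Product: 10 methyl (3Z,6Z)-3,7-dimethylnona-3,6,8-trienoate
Conditions: tributyl(vinyl)stannane, Pd2(dba)3 (2.5 mol %), AsPh3, NMP, rt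
Reagents that add atoms: tributyl(vinyl)stannane, C=C[Sn](CCCC)(CCCC)CCCC
Why: Stille cross-coupling proceeds with retention of alkene geometry, so the new vinyl group (C5 and the metathesis terminus) ends cis to C2.

Step 7
Reactants: 10 methyl (3Z,6Z)-3,7-dimethylnona-3,6,8-trienoate
Product: 11 (3Z,6Z)-3,7-dimethylnona-3,6,8-trienal
Conditions: i-Bu2AlH (1.1 equiv), CH2Cl2, −78 °C; Rochelle salt work-up; used crude
Reagents that add atoms: none
Why: Low-temperature DIBAL-H reduction stops at the aluminium hemiacetal, which releases the C8 aldehyde on work-up; no other reducible group is present.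

Step 8
Reactants: 11 (3Z,6Z)-3,7-dimethylnona-3,6,8-trienal; 4 methyl (2Z)-2-(bromomethyl)penta-2,4-dienoate
Product: 13 racemic methyl (3R*,4R*,6Z,9Z)-3-ethenyl-4-hydroxy-6,10-dimethyl-2-methylidenedodeca-6,9,11-trienoate, via allylindium dibromide 12 (not isolated)
Conditions: indium powder (1.5 equiv), THF/H2O 1:1, rt; neutral work-up
Reagents that add atoms: none
Why: Indium-mediated Barbier allylation in which the pentadienylindium reacts at its γ-carbon (C7) through a six-membered chair transition state that places vinyl and OH syn, giving the racemic (7R*,8R*) hydroxy ester.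

Step 9
Reactants: 13 racemic syn hydroxy ester
Product: 14 methyl (3R,4R)-3-ethenyl-4-hydroxy-2-methylidene-5-{(2S,3R)-2-methyl-3-[(2Z)-3-methylpenta-2,4-dien-1-yl]oxiran-2-yl}pentanoate
Conditions: VO(OiPr)3 (2 mol %), trans-N,N′-dihydroxy-N,N′-bis(2,2-diarylacetyl)cyclohexane-1,2-diamine (4 mol %, the enantiomer required for 14), cumene hydroperoxide (0.55 equiv), toluene, 0 °C, stopped near 50 % conversion
Reagents that add atoms: cumene hydroperoxide, CC(C)(OO)c1ccccc1
Why: Hydroxyl-directed homoallylic epoxidation run as a kinetic resolution: in the chair transition state the C8 substituent must be equatorial (an axial one clashes with the C10 methyl), so the (8R)-alcohol gives the (1R,10S)-oxirane, the matched (7R,8R)-enantiomer reacts fast, and the unreacted (7S,8S)-enantiomer is removed by chromatography.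

Step 10
Reactants: 14 epoxy hydroxy ester
Product: 15 methyl (1R,7R,8R,10S,3Z,5Z)-1,10-epoxy-8-hydroxygermacra-3,5,11(13)-trien-12-oate
Conditions: second-generation Grubbs catalyst (H2IMes)(PCy3)Cl2Ru=CHPh (10 mol %), CH2Cl2 (1 mM), 40 °C
Reagents that add atoms: none
Why: Ring-closing metathesis joins the C7 vinyl group to the terminal CH=CH2 of the diene; the cis-oxirane and the Z-trisubstituted alkene pre-fold the chain and the ten-membered ring is expected to force the new C5=C6 bond to be Z.

Step 11
Reactants: 15 macrocyclic dienol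
Product: 16 methyl (1R,5S,6R,7R,8R,10S,3Z)-1,10:5,6-diepoxy-8-hydroxygermacra-3,11(13)-dien-12-oate
Conditions: VO(acac)2 (5 mol %), t-BuOOH (1.3 equiv), CH2Cl2, 0 °C
Reagents that add atoms: tert-butyl hydroperoxide, CC(C)(C)OO
Why: Vanadium-catalysed hydroxyl-directed epoxidation of the homoallylic C5=C6 bond: with H7 eclipsing the alkene (allylic 1,3-strain) the vanadate on O8 reaches only the face on the C8 side, giving the (5S,6R)-oxirane, and the C3=C4 bond is out of reach.

Step 12
Reactants: 16 diepoxy alcohol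
Product: 17 methyl (1R,5S,6R,7R,8R,10S,3Z)-1,10:5,6-diepoxy-8-(methacryloyloxy)germacra-3,11(13)-dien-12-oate
Conditions: methacrylic anhydride (1.5 equiv), Et3N, DMAP (cat.), CH2Cl2, 0 °C
Reagents that add atoms: methacrylic anhydride, C=C(C)C(=O)OC(=O)C(C)=C
Why: DMAP-catalysed acylation of the only hydroxyl group installs the C8 methacrylate under basic conditions that leave both oxiranes intact.

Step 13
Reactants: 17 vinyl oxirane methacrylate
Product: 19 (1R,3S,6S,7R,8R,10S,4Z)-3-acetoxy-1,10-epoxy-8-(methacryloyloxy)germacra-4,11(13)-dien-12,6-olide, via hydroxy ester 18 (not isolated)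
Conditions: Pd(PPh3)4 (5 mol %), AcOH (3 equiv), THF, 0 °C to rt; then 2-pyridone (20 mol %), 40 °C
Reagents that add atoms: acetic acid, CC(=O)O
Why: Proposed new method: zerovalent palladium ionises the vinyl oxirane anti to the C5–O bond to a 2-methyl-η3-allyl complex (C3–C4–C5) whose two ring bonds are anti in the U-shaped cis,cis ring, acetate attacks the distal terminus C3 anti to palladium (double inversion, net cis-1,4), which sets 3S and the 4Z alkene, and the C6 oxygen fixed in step 11 then closes the cis-fused γ-lactone onto the methyl ester; the closest known reaction is the palladium-catalysed cis-1,4 addition of carboxylic acids to cyclopentadiene and cyclohexadiene monoepoxides (Tsuji–Trost-type substitution), which has not been shown on a ten-membered diene monoepoxide or coupled to lactonisation.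

Step 14
Reactants: 19 15-deoxy lactone
Product: 20 (1R,3S,6S,7R,8R,10S,4Z)-3-acetoxy-1,10-epoxy-15-hydroxy-8-(methacryloyloxy)germacra-4,11(13)-dien-12,6-olide (CNP0319155.2)
Conditions: SeO2 (0.3 equiv), t-BuOOH (3 equiv), CH2Cl2, rt
Reagents that add atoms: selenium dioxide, O=[Se]=O; tert-butyl hydroperoxide, CC(C)(C)OO
Why: Selenium dioxide allylic oxidation (ene reaction then 2,3-sigmatropic shift) hydroxylates the methyl group trans to C6 on the more substituted alkene carbon and keeps the 4Z geometry, as in the known C14 hydroxylation of parthenolide, while the C3 and C6 methine hydrogens are deactivated by their oxygen substituents.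

## Compound list

1 | acrolein (prop-2-enal) | C=CC=O | starting material
2 | methyl acrylate | C=CC(=O)OC | starting material
3 | methyl 3-hydroxy-2-methylidenepent-4-enoate (racemic) | C=CC(O)C(=C)C(=O)OC | intermediate
4 | methyl (2Z)-2-(bromomethyl)penta-2,4-dienoate | BrC/C(C(=O)OC)=C\C=C | intermediate
5 | 3-methylanisole (1-methoxy-3-methylbenzene) | COc1cccc(C)c1 | starting material
6 | 1-methoxy-5-methylcyclohexa-1,4-diene | COC1=CCC=C(C)C1 | intermediate
7 | methyl (3Z)-6-hydroperoxy-6-methoxy-3-methylhex-3-enoate (racemic, not isolated) | COC(=O)C/C(C)=C\CC(OC)OO | intermediate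
8 | methyl (3Z)-3-methyl-6-oxohex-3-enoate | COC(=O)C/C(C)=C\CC=O | intermediate
9 | methyl (3Z,6Z)-7-iodo-3-methylocta-3,6-dienoate | COC(=O)C/C(C)=C\C/C=C(\I)C | intermediate
10 | methyl (3Z,6Z)-3,7-dimethylnona-3,6,8-trienoate | COC(=O)C/C(C)=C\C/C=C(C)\C=C | intermediate
11 | (3Z,6Z)-3,7-dimethylnona-3,6,8-trienal | O=CC/C(C)=C\C/C=C(C)\C=C | intermediate
12 | [(2Z)-2-(methoxycarbonyl)penta-2,4-dien-1-yl]indium dibromide (not isolated) | Br[In](Br)C/C(C(=O)OC)=C\C=C | intermediate
13 | methyl (3R*,4R*,6Z,9Z)-3-ethenyl-4-hydroxy-6,10-dimethyl-2-methylidenedodeca-6,9,11-trienoate (racemate; the 3R,4R enantiomer, 7R,8R in germacrane numbering, is drawn) | COC(=O)C(=C)[C@@H](C=C)[C@H](O)C/C(C)=C\C/C=C(C)\C=C | intermediate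
14 | methyl (3R,4R)-3-ethenyl-4-hydroxy-2-methylidene-5-{(2S,3R)-2-methyl-3-[(2Z)-3-methylpenta-2,4-dien-1-yl]oxiran-2-yl}pentanoate | COC(=O)C(=C)[C@@H](C=C)[C@H](O)C[C@]1(C)O[C@@H]1C/C=C(C)\C=C | intermediate
15 | methyl (1R,7R,8R,10S,3Z,5Z)-1,10-epoxy-8-hydroxygermacra-3,5,11(13)-trien-12-oate | O[C@@H]1C[C@]2(C)O[C@@H]2C/C=C(C)\C=C/[C@@H]1C(=C)C(=O)OC | intermediate
16 | methyl (1R,5S,6R,7R,8R,10S,3Z)-1,10:5,6-diepoxy-8-hydroxygermacra-3,11(13)-dien-12-oate | O[C@@H]1C[C@]2(C)O[C@@H]2C/C=C(C)\[C@@H]3O[C@@H]3[C@@H]1C(=C)C(=O)OC | intermediate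
17 | methyl (1R,5S,6R,7R,8R,10S,3Z)-1,10:5,6-diepoxy-8-(methacryloyloxy)germacra-3,11(13)-dien-12-oate | C=C(C)C(=O)O[C@@H]1C[C@]2(C)O[C@@H]2C/C=C(C)\[C@@H]3O[C@@H]3[C@@H]1C(=C)C(=O)OC | intermediate
18 | methyl (1R,3S,6S,7S,8R,10S,4Z)-3-acetoxy-1,10-epoxy-6-hydroxy-8-(methacryloyloxy)germacra-4,11(13)-dien-12-oate (not isolated) | C=C(C)C(=O)O[C@@H]1C[C@]2(C)O[C@@H]2C[C@H](OC(C)=O)/C(C)=C\[C@H](O)[C@@H]1C(=C)C(=O)OC | intermediate
19 | (1R,3S,6S,7R,8R,10S,4Z)-3-acetoxy-1,10-epoxy-8-(methacryloyloxy)germacra-4,11(13)-dien-12,6-olide | C=C(C)C(=O)O[C@@H]1C[C@]2(C)O[C@@H]2C[C@H](OC(C)=O)/C(C)=C\[C@@H]2OC(=O)C(=C)[C@@H]21 | intermediate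
20 | (1R,3S,6S,7R,8R,10S,4Z)-3-acetoxy-1,10-epoxy-15-hydroxy-8-(methacryloyloxy)germacra-4,11(13)-dien-12,6-olide | C=C(C)C(=O)O[C@@H]1C[C@]2(C)O[C@@H]2C[C@H](OC(C)=O)/C(CO)=C\[C@@H]2OC(=O)C(=C)[C@@H]21 | target

## Step count and risks

Total step count: 14 (two steps to bromide 4, twelve in the main line).
Longest linear sequence: 12 steps (3-methylanisole 5 to target 20, steps 3–14).

Three steps most likely to fail:

Step 10 (ring-closing metathesis). A ten-membered ring holding a cis,cis-1,3-diene is strained, so oligomers or the 5E isomer may form. The fallback swaps the order of the two C–C bonds and sets out from aldehyde 11 and bromide 4. Z-selective cross-metathesis of the diene terminus of 11 with the vinyl group of 4 (cyclometalated ruthenium catalyst Ru(NO3)(=CH-C6H4-2-OiPr) carrying a C,C-chelating N-adamantyl-N′-mesityl-imidazolin-2-ylidene) gives methyl (2Z,4Z,6Z,9Z)-2-(bromomethyl)-6,10-dimethyl-12-oxododeca-2,4,6,9-tetraenoate F5. Indium powder at high dilution converts it, through its allylindium dibromide F6, by intramolecular Barbier allylation at C7–C8 into racemic methyl (7R*,8R*,1(10)Z,3Z,5Z)-8-hydroxygermacra-1(10),3,5,11(13)-tetraen-12-oate F7. Both hydroxyl-directed epoxidations are then run in one flask with the chiral vanadium catalyst of step 9 (ligand of the handedness required here; 2.2 equiv hydroperoxide), which resolves F7 and gives 16, where the route is rejoined.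

Step 13 (the proposed new step). The η3-allyl intermediate may lose a β-hydrogen, isomerise syn/anti, or be attacked at C5, and the allylic acetate formed could re-ionise.

Step 9 (kinetic resolution by directed epoxidation). The selectivity factor on this secondary homoallylic alcohol is untested, and the matched ligand sense is to be found in a two-run screen. The fallback fixes the absolute configuration before the Barbier step and sets out from ester 10. LiAlH4 gives (3Z,6Z)-3,7-dimethylnona-3,6,8-trien-1-ol F1. Enantioselective vanadium/bishydroxamic acid epoxidation of this primary homoallylic alcohol gives 2-{(2S,3R)-2-methyl-3-[(2Z)-3-methylpenta-2,4-dien-1-yl]oxiran-2-yl}ethan-1-ol F2. Buffered Dess–Martin oxidation gives 2-{(2S,3R)-2-methyl-3-[(2Z)-3-methylpenta-2,4-dien-1-yl]oxiran-2-yl}acetaldehyde F3, used at once. The indium Barbier reaction with 4 then gives 14 together with its (3S,4S)-diastereomer, methyl (3S,4S)-3-ethenyl-4-hydroxy-2-methylidene-5-{(2S,3R)-2-methyl-3-[(2Z)-3-methylpenta-2,4-dien-1-yl]oxiran-2-yl}pentanoate F4, separated by chromatography; the route is rejoined at 14.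

Further compounds
F1 | step 9 | (3Z,6Z)-3,7-dimethylnona-3,6,8-trien-1-ol | OCC/C(C)=C\C/C=C(C)\C=C
F2 | step 9 | 2-{(2S,3R)-2-methyl-3-[(2Z)-3-methylpenta-2,4-dien-1-yl]oxiran-2-yl}ethan-1-ol | OCC[C@]1(C)O[C@@H]1C/C=C(C)\C=C
F3 | step 9 | 2-{(2S,3R)-2-methyl-3-[(2Z)-3-methylpenta-2,4-dien-1-yl]oxiran-2-yl}acetaldehyde | O=CC[C@]1(C)O[C@@H]1C/C=C(C)\C=C
F4 | step 9 | methyl (3S,4S)-3-ethenyl-4-hydroxy-2-methylidene-5-{(2S,3R)-2-methyl-3-[(2Z)-3-methylpenta-2,4-dien-1-yl]oxiran-2-yl}pentanoate | COC(=O)C(=C)[C@H](C=C)[C@@H](O)C[C@]1(C)O[C@@H]1C/C=C(C)\C=C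
F5 | step 10 | methyl (2Z,4Z,6Z,9Z)-2-(bromomethyl)-6,10-dimethyl-12-oxododeca-2,4,6,9-tetraenoate | O=CC/C(C)=C\C/C=C(C)\C=C/C=C(\CBr)C(=O)OC
F6 | step 10 | {(2Z,4Z,6Z,9Z)-2-(methoxycarbonyl)-6,10-dimethyl-12-oxododeca-2,4,6,9-tetraen-1-yl}indium dibromide | O=CC/C(C)=C\C/C=C(C)\C=C/C=C(\C[In](Br)Br)C(=O)OC
F7 | step 10 | racemic methyl (7R*,8R*,1(10)Z,3Z,5Z)-8-hydroxygermacra-1(10),3,5,11(13)-tetraen-12-oate (7R,8R enantiomer drawn) | O[C@@H]1C/C(C)=C\C/C=C(C)\C=C/[C@@H]1C(=C)C(=O)OC
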